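Ring A of this cis-fused eremophilane carries cis methyl groups on C4 and C5 and a C2 ketone para to C5. This pattern is disconnected to tiglaldehyde and a 2-silyloxy-1,3-diene. One catalytic enantioselective Diels–Alder reaction forms C3–C4 and C5–C10, closes ring A and sets C4, C5 and C10. The diene precursor is an (E)-penta-1,3-diene bearing a triisopropylsilyl enol ether at C2 and a silyl-protected hydroxymethyl arm (C9). Afterwards the formyl group is homologated to a prenyl chain, C9 is extended by one carbon, a carbonyl-ene reaction closes ring B, and C9 is inverted before esterification.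

Key step: step 3

Remark: atom labels follow eremophilane numbering (ring A: C1–C5, C10; ring B: C5–C10); β denotes the face of the C5 methyl group, α the opposite face.
Remark: both oxygen substituents of the diene are carried as bulky silyl groups (triisopropylsilyl enol ether, tert-butyldiphenylsilyl ether), which should tolerate the cationic boron Lewis acid better than smaller or benzylic groups.
Assumption: the (R)-configured oxazaborolidine is specified because the formyl C–H···O binding model for α-substituted enals predicts attack on the Si face of the enal α-carbon (C5) with this antipode; the (S)-antipode would be used if the sense proved opposite.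

Step 1
Reactants: 1 (tert-butyldiphenylsilyloxy)acetaldehyde; 2 1-(triphenylphosphoranylidene)propan-2-one
Product: 3 (E)-5-(tert-butyldiphenylsilyloxy)pent-3-en-2-one
Conditions: CH2Cl2, rt to 40 °C
Reagents that add atoms: none
Why: Wittig olefination with a stabilised acyl ylide should give the (E)-enone selectively, no stereocentre being formed.

Step 2
Reactants: 3 (E)-5-(tert-butyldiphenylsilyloxy)pent-3-en-2-one
Product: 4 (E)-5-(tert-butyldiphenylsilyloxy)-2-(triisopropylsilyloxy)penta-1,3-diene
Conditions: i-Pr3SiOTf, Et3N, CH2Cl2, 0 °C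
Reagents that add atoms: triisopropylsilyl trifluoromethanesulfonate, CC(C)[Si](C(C)C)(C(C)C)OS(=O)(=O)C(F)(F)F
Why: Silyl enol ether formation by soft enolisation (O-silylation, then removal of a methyl proton by the amine) should give the cross-conjugated 2-silyloxydiene with the E-alkene untouched.

Step 3
Reactants: 4 (E)-5-(tert-butyldiphenylsilyloxy)-2-(triisopropylsilyloxy)penta-1,3-diene; 5 tiglaldehyde, (E)-2-methylbut-2-enal
Product: 6 ring-A cycloadduct, (1R,2S,6S)-2-[(tert-butyldiphenylsilyloxy)methyl]-1,6-dimethyl-4-(triisopropylsilyloxy)cyclohex-3-ene-1-carbaldehyde (C5 formyl and β-methyl, C4 β-methyl, C10 α-CH2OSi, enol ether C1=C2)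
Conditions: (R)-tetrahydro-1-(2-methylphenyl)-3,3-diphenyl-1H,3H-pyrrolo[1,2-c][1,3,2]oxazaborole (20 mol %), HN(SO2CF3)2 (17 mol %), CH2Cl2, −78 to −20 °C
Reagents that add atoms: none
Why: The protonated oxazaborolidine binds the formyl oxygen of s-trans tiglaldehyde and lowers its LUMO, and the electron-rich diene adds in a concerted, asynchronous [4+2] cycloaddition in which the nucleophilic terminus C3 bonds to the β-carbon C4 slightly ahead of the C10–C5 bond. The closest known reaction type is the oxazaborolidinium-catalysed enantioselective Diels–Alder reaction of α-substituted enals with 2-silyloxybuta-1,3-dienes. Ring A is closed by this intermolecular cycloaddition, suprafacial on both partners, so the six-membered ring arises from two new σ-bonds between two fragments and not from cyclisation of a chain. C4 and C5 inherit their cis methyl/methyl relation from the E geometry of the enal, C10 is set relative to C5 by the endo position of the formyl group (formyl cis to the CH2OSi arm of the E-diene), and the absolute sense of all three should come from the catalyst shielding one face of the bound enal. Regioselectivity is secured because the 2-silyloxy group and the C10 substituent polarise the diene in the same direction, endo selectivity by secondary overlap with the formyl group in the absence of a bridging methylene, and the bulky silyl groups should suppress Mukaiyama-type addition and catalyst binding.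

Step 4
Reactants: 6 ring-A cycloadduct
Product: 8 keto aldehyde (ring-A cyclohexanone, C2=O, with 4β-methyl, 5β-methyl, 5α-CH2CHO and 10α-CH2OSi(t-Bu)Ph2), via bis-enol ether 7 (not isolated)
Conditions: MeOCH2PPh3Cl, KN(SiMe3)2, THF, 0 °C to rt; then 2 M aq HCl, rt
Reagents that add atoms: (methoxymethyl)triphenylphosphonium chloride, COC[P+](c1ccccc1)(c1ccccc1)c1ccccc1.[Cl-]; water, O
Why: Wittig methoxymethylenation of the non-enolisable neopentyl aldehyde followed by acid hydrolysis of both enol ethers in the same flask should give the one-carbon homologated aldehyde (C7) and the C2 ketone, while C4, C5 and C10 are not α to a carbonyl group and stay untouched.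

Step 5
Reactants: 8 keto aldehyde
Product: 9 prenyl ketone (as 8, with 5α-(3-methylbut-2-enyl) in place of 5α-CH2CHO)
Conditions: i-PrPPh3I, n-BuLi, THF, 0 °C; then 8, −78 to 0 °C
Reagents that add atoms: isopropyltriphenylphosphonium iodide, CC(C)[P+](c1ccccc1)(c1ccccc1)c1ccccc1.[I-]
Why: Wittig olefination with a hindered non-stabilised ylide should take place at the unhindered aldehyde far faster than at the ketone at low temperature and so give the prenyl group, no stereocentre being formed.

Step 6
Reactants: 9 prenyl ketone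
Product: 10 ethylene ketal of 9 at C2
Conditions: HOCH2CH2OH, pyridinium p-toluenesulfonate, benzene, reflux (Dean–Stark)
Reagents that add atoms: ethylene glycol, OCCO
Why: Acid-catalysed ketalisation with azeotropic removal of water should mask the C2 ketone before organolithium and hydride reagents are used, the mild pyridinium acid leaving the trisubstituted alkene and the silyl ether intact.

Step 7
Reactants: 10 ethylene ketal
Product: 11 primary alcohol (10 with free 10α-CH2OH)
Conditions: Bu4NF, THF, rt
Reagents that add atoms: none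
Why: Fluoride-mediated silyl ether cleavage should free the C9 alcohol, the ketal and the alkene being inert to fluoride.

Step 8
Reactants: 11 primary alcohol
Product: 12 C9 aldehyde (10α-formyl)
Conditions: Dess–Martin periodinane, NaHCO3, CH2Cl2, 0 °C to rt
Reagents that add atoms: none
Why: Dess–Martin oxidation under buffered, non-basic conditions should give the aldehyde without epimerising the adjacent C10 centre, and the crude aldehyde is used at once.

Step 9
Reactants: 12 C9 aldehyde
Product: 13 (9R)-carbinol, 10α-[(R)-hydroxy(1,3-dithian-2-yl)methyl] (9β-oxygen series)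
Conditions: 1,3-dithiane, n-BuLi, THF, −30 °C; then 12, −78 °C; then H2O
Reagents that add atoms: 1,3-dithiane, C1CSCSC1
Why: Corey–Seebach addition of 2-lithio-1,3-dithiane as a formyl anion equivalent introduces C8, and by the Felkin–Anh model the nucleophile should attack anti to the quaternary C5 with the carbonyl oxygen on the side of C1, which favours the (9R)-carbinol.

Step 10
Reactants: 13 (9R)-carbinol
Product: 14 tert-butyldimethylsilyl ether of 13
Conditions: t-BuMe2SiOTf, 2,6-lutidine, CH2Cl2, −78 to 0 °C
Reagents that add atoms: tert-butyldimethylsilyl trifluoromethanesulfonate, CC(C)(C)[Si](C)(C)OS(=O)(=O)C(F)(F)F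
Why: Silylation of the hindered secondary alcohol with a silyl triflate and a hindered pyridine base should place a bulky, non-chelating group on O9 that later steers the ring closure.

Step 11
Reactants: 14 silyl ether
Product: 15 (9R)-α-silyloxy aldehyde (C8 formyl on C9)
Conditions: MeI, CaCO3, MeCN/H2O (9:1), 45 °C
Reagents that add atoms: water, O
Why: S-alkylative hydrolysis of the dithioacetal under buffered conditions should release the aldehyde without touching the ketal, the trisubstituted alkene or the C9 centre.

Step 12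
Reactants: 15 (9R)-α-silyloxy aldehyde
Product: 16 cis-fused decalin (C2 ethylene ketal, 4β,5β-dimethyl, 10β-H, 7β-isopropenyl, 8α-OH, 9β-OSi(t-Bu)Me2)
Conditions: Me2AlCl (1.5 equiv), CH2Cl2, −78 to −40 °C
Reagents that add atoms: none
Why: In this intramolecular carbonyl-ene reaction (citronellal-to-isopulegol type) C7 of the prenyl group attacks the aluminium-bound aldehyde with transfer of a methyl hydrogen through a chair-like transition state in which the bulky 9β-silyloxy group (C–O anti to the incoming alkene, Felkin-type), the carbonyl oxygen and the isopropylidene unit are all equatorial, which should set 8α-OH and 7β-isopropenyl trans to each other and close ring B by 6-membered ring formation between C7 and C8.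

Step 13
Reactants: 16 decalin alcohol
Product: 17 8α-acetate of 16
Conditions: Ac2O, Et3N, 4-(dimethylamino)pyridine (cat.), CH2Cl2, rt
Reagents that add atoms: acetic anhydride, CC(=O)OC(C)=O
Why: Nucleophile-catalysed acylation of the equatorial secondary alcohol should give the C8 acetate, no stereocentre being touched.

Step 14
Reactants: 17 acetate silyl ether
Product: 18 8α-acetoxy-9β-ol
Conditions: HF·pyridine, pyridine, THF, 0 °C to rt
Reagents that add atoms: none
Why: Desilylation with buffered hydrogen fluoride should expose the equatorial 9β-hydroxyl without ketal hydrolysis and, since no basic alkoxide is formed, without acetyl migration.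

Step 15
Reactants: 18 8α-acetoxy-9β-ol
Product: 19 8α-acetoxy-9-ketone
Conditions: Dess–Martin periodinane, NaHCO3, CH2Cl2, 0 °C
Reagents that add atoms: none
Why: Dess–Martin oxidation should remove the relay stereocentre at C9, the neutral buffered medium protecting the epimerisable C8 and C10 positions.

Step 16
Reactants: 19 8α-acetoxy-9-ketone
Product: 20 8α-acetoxy-9α-ol
Conditions: LiBH(s-Bu)3, THF, −78 °C; then AcOH, −78 °C
Reagents that add atoms: none
Why: In this substrate-controlled hydride reduction axial delivery on the α face is blocked by the syn-axial C5–C4 bond of the cis-decalin, so the bulky hydride should enter equatorially from the β face and give the axial 9α-alcohol cis to the acetate, the cold acidic quench protonating the alkoxide before the acetyl group can migrate.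

Step 17
Reactants: 20 8α-acetoxy-9α-ol; 21 tiglic acid, (E)-2-methylbut-2-enoic acid
Product: 22 8α-acetoxy-9α-tigloyloxy C2 ethylene ketal
Conditions: 21, 2,4,6-trichlorobenzoyl chloride, Et3N, toluene, rt; then 20, 4-(dimethylamino)pyridine, toluene, 40 °C
Reagents that add atoms: none
Why: Yamaguchi esterification through the mixed anhydride, which transfers tiglic acid without double-bond isomerisation, should acylate the hindered axial 9α-hydroxyl with retention at C9.

Step 18
Reactants: 22 ketal diester
Product: 23 target, (4S,5R,7R,8R,9S,10S)-8-acetoxy-9-[(E)-2-methylbut-2-enoyloxy]eremophil-11-en-2-one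
Conditions: 1 M aq HCl, THF, 0 °C to rt
Reagents that add atoms: water, O
Why: Mild acid-catalysed ketal hydrolysis should release the C2 ketone, the two esters and the isopropenyl group being stable to dilute acid at room temperature.

Compound list
1 | (tert-butyldiphenylsilyloxy)acetaldehyde | O=CCO[Si](c1ccccc1)(c1ccccc1)C(C)(C)C | starting material
2 | 1-(triphenylphosphoranylidene)propan-2-one | CC(=O)C=P(c1ccccc1)(c1ccccc1)c1ccccc1 | starting material
3 | (E)-5-(tert-butyldiphenylsilyloxy)pent-3-en-2-one | CC(=O)/C=C/CO[Si](c1ccccc1)(c1ccccc1)C(C)(C)C | intermediate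
4 | (E)-5-(tert-butyldiphenylsilyloxy)-2-(triisopropylsilyloxy)penta-1,3-diene | C=C(O[Si](C(C)C)(C(C)C)C(C)C)/C=C/CO[Si](c1ccccc1)(c1ccccc1)C(C)(C)C | intermediate
5 | tiglaldehyde, (E)-2-methylbut-2-enal | C/C=C(\C)C=O | starting material
6 | ring-A cycloadduct, (1R,2S,6S)-2-[(tert-butyldiphenylsilyloxy)methyl]-1,6-dimethyl-4-(triisopropylsilyloxy)cyclohex-3-ene-1-carbaldehyde | O=C[C@@]1(C)[C@H](C=C(O[Si](C(C)C)(C(C)C)C(C)C)C[C@@H]1C)CO[Si](c1ccccc1)(c1ccccc1)C(C)(C)C | intermediate
7 | bis-enol ether, 6 with the formyl group converted into CH=CH–OMe (E/Z mixture) | COC=C[C@@]1(C)[C@H](C=C(O[Si](C(C)C)(C(C)C)C(C)C)C[C@@H]1C)CO[Si](c1ccccc1)(c1ccccc1)C(C)(C)C | intermediate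
8 | keto aldehyde, ring-A cyclohexanone (C2=O) with 4β-methyl, 5β-methyl, 5α-CH2CHO, 10α-CH2OSi(t-Bu)Ph2 | O=CC[C@@]1(C)[C@H](CC(=O)C[C@@H]1C)CO[Si](c1ccccc1)(c1ccccc1)C(C)(C)C | intermediate
9 | prenyl ketone, as 8 with 5α-(3-methylbut-2-enyl) | CC(C)=CC[C@@]1(C)[C@H](CC(=O)C[C@@H]1C)CO[Si](c1ccccc1)(c1ccccc1)C(C)(C)C | intermediate
10 | C2 ethylene ketal of 9 | CC(C)=CC[C@@]1(C)[C@H](CC2(OCCO2)C[C@@H]1C)CO[Si](c1ccccc1)(c1ccccc1)C(C)(C)C | intermediate
11 | primary alcohol, 10α-CH2OH | CC(C)=CC[C@@]1(C)[C@H](CC2(OCCO2)C[C@@H]1C)CO | intermediate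
12 | C9 aldehyde, 10α-CHO | CC(C)=CC[C@@]1(C)[C@H](CC2(OCCO2)C[C@@H]1C)C=O | intermediate
13 | (9R)-carbinol, 10α-[(R)-hydroxy(1,3-dithian-2-yl)methyl] | CC(C)=CC[C@@]1(C)[C@H](CC2(OCCO2)C[C@@H]1C)[C@@H](O)C1SCCCS1 | intermediate
14 | tert-butyldimethylsilyl ether of 13 | CC(C)=CC[C@@]1(C)[C@H](CC2(OCCO2)C[C@@H]1C)[C@@H](O[Si](C)(C)C(C)(C)C)C1SCCCS1 | intermediate
15 | (9R)-α-silyloxy aldehyde | CC(C)=CC[C@@]1(C)[C@H](CC2(OCCO2)C[C@@H]1C)[C@@H](O[Si](C)(C)C(C)(C)C)C=O | intermediate
16 | cis-decalin, C2 ethylene ketal, 7β-isopropenyl, 8α-OH, 9β-OSi(t-Bu)Me2, 10β-H, 4β,5β-dimethyl | C=C(C)[C@H]1C[C@@]2(C)[C@H](CC3(OCCO3)C[C@@H]2C)[C@@H](O[Si](C)(C)C(C)(C)C)[C@@H]1O | intermediate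
17 | 8α-acetate of 16 | C=C(C)[C@H]1C[C@@]2(C)[C@H](CC3(OCCO3)C[C@@H]2C)[C@@H](O[Si](C)(C)C(C)(C)C)[C@@H]1OC(C)=O | intermediate
18 | 8α-acetoxy-9β-ol | C=C(C)[C@H]1C[C@@]2(C)[C@H](CC3(OCCO3)C[C@@H]2C)[C@@H](O)[C@@H]1OC(C)=O | intermediate
19 | 8α-acetoxy-9-ketone | C=C(C)[C@H]1C[C@@]2(C)[C@H](CC3(OCCO3)C[C@@H]2C)C(=O)[C@@H]1OC(C)=O | intermediate
20 | 8α-acetoxy-9α-ol | C=C(C)[C@H]1C[C@@]2(C)[C@H](CC3(OCCO3)C[C@@H]2C)[C@H](O)[C@@H]1OC(C)=O | intermediate
21 | tiglic acid, (E)-2-methylbut-2-enoic acid | C/C=C(\C)C(=O)O | starting material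
22 | 8α-acetoxy-9α-tigloyloxy C2 ethylene ketal | C=C(C)[C@H]1C[C@@]2(C)[C@H](CC3(OCCO3)C[C@@H]2C)[C@H](OC(=O)/C(C)=C/C)[C@@H]1OC(C)=O | intermediate
23 | (4S,5R,7R,8R,9S,10S)-8-acetoxy-9-[(E)-2-methylbut-2-enoyloxy]eremophil-11-en-2-one, CNP0204573.1 | C=C(C)[C@H]1C[C@@]2(C)[C@H](CC(=O)C[C@@H]2C)[C@H](OC(=O)/C(C)=C/C)[C@@H]1OC(C)=O | target

Total step count: 18. Longest linear sequence: 18 steps (1 to 23); 5 and 21 enter as commercial materials.

Steps most likely to fail

Step 3. The β-methyl group slows the cycloaddition, so that catalyst decay, silyl transfer or Mukaiyama-type addition of the enol ether, and erosion of endo or facial selectivity can take over. The fallback sets out from 4 and 5 and gives up catalyst control: the cycloaddition is run with an achiral Lewis acid (Me2AlCl, CH2Cl2, −78 °C) to give the racemic ring-A cycloadduct F1. Condensation with (1R,2R)-N,N'-dimethyl-1,2-diphenylethane-1,2-diamine (4 Å molecular sieves, Et2O) should convert it into the imidazolidine of 6 F2 and the diastereomeric imidazolidine of the enantiomer F3, which are separated by chromatography. Mild hydrolysis of F2 (Et2O/dilute aqueous citric acid, 0 °C) returns enantiopure 6, where the route is rejoined.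

Step 9. Facial discrimination in the carbon–carbon bond formation at C9 may be weak or reversed, which would starve the route of the (9R)-carbinol.

Step 17. Acylation of the hindered axial hydroxyl may be sluggish, and base-mediated migration of the acetyl group from O8 to O9 can then scramble the two esters. The fallback sets out from 20 and reverses the order of the esterifications. Methanolysis (K2CO3, MeOH, 0 °C) gives the 8α,9α-diol F4. Selective silylation of the equatorial 8-hydroxyl (Et3SiCl, imidazole, CH2Cl2, −20 °C) gives the 8-O-triethylsilyl ether F5. Yamaguchi esterification with 21 under forcing conditions, now without an acyl neighbour, gives the 9-tiglate F6. HF·pyridine frees the 8-hydroxyl to give the 8-ol 9-tiglate F7, and acetylation (Ac2O, Et3N, 4-(dimethylamino)pyridine) gives 22, where the route is rejoined.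

Further compounds
F1 | step 3 | racemic ring-A cycloadduct (6 and its enantiomer) | O=C[C@@]1(C)[C@H](C=C(O[Si](C(C)C)(C(C)C)C(C)C)C[C@@H]1C)CO[Si](c1ccccc1)(c1ccccc1)C(C)(C)C.O=C[C@]1(C)[C@@H](C=C(O[Si](C(C)C)(C(C)C)C(C)C)C[C@H]1C)CO[Si](c1ccccc1)(c1ccccc1)C(C)(C)C
F2 | step 3 | imidazolidine of 6 with the (1R,2R)-diamine | CN1[C@H](c2ccccc2)[C@@H](c2ccccc2)N(C)C1[C@@]1(C)[C@H](C=C(O[Si](C(C)C)(C(C)C)C(C)C)C[C@@H]1C)CO[Si](c1ccccc1)(c1ccccc1)C(C)(C)C
F3 | step 3 | diastereomeric imidazolidine of the enantiomer of 6 | CN1[C@H](c2ccccc2)[C@@H](c2ccccc2)N(C)C1[C@]1(C)[C@@H](C=C(O[Si](C(C)C)(C(C)C)C(C)C)C[C@H]1C)CO[Si](c1ccccc1)(c1ccccc1)C(C)(C)C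
F4 | step 17 | 8α,9α-diol | C=C(C)[C@H]1C[C@@]2(C)[C@H](CC3(OCCO3)C[C@@H]2C)[C@H](O)[C@@H]1O
F5 | step 17 | 8-O-triethylsilyl ether of the diol | C=C(C)[C@H]1C[C@@]2(C)[C@H](CC3(OCCO3)C[C@@H]2C)[C@H](O)[C@@H]1O[Si](CC)(CC)CC
F6 | step 17 | 8-O-triethylsilyl 9-tiglate | C=C(C)[C@H]1C[C@@]2(C)[C@H](CC3(OCCO3)C[C@@H]2C)[C@H](OC(=O)/C(C)=C/C)[C@@H]1O[Si](CC)(CC)CC
F7 | step 17 | 8-ol 9-tiglate | C=C(C)[C@H]1C[C@@]2(C)[C@H](CC3(OCCO3)C[C@@H]2C)[C@H](OC(=O)/C(C)=C/C)[C@@H]1O
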